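The earlier runs and the new flask stem from a simulated flask for substances that don't exist.

4 questions stand on this flask: 3 shares of target and a lead.

| flask | substrate | catalyst | remark | time |
|---|---|---|---|---|
| violet | 0.72 M | 5.5 mol% | run made earlier |  |
| green | 0.72 M | 8.2 mol% | run made earlier |  |
| flask | 0.72 M | 11 mol% |  | 50 min |

| run | time / min | target / % | isomer of the product A / % |
|---|---|---|---|
| violet | 3.00 | 18 | 23 |
| violet | 5.00 | 14 | 34 |
| violet | 8.00 | 15 | 42 |
| violet | 12.0 | 16 | 46 |
| violet | 15.0 | 15 | 51 |
| violet | 25.0 | 9 | 53 |
| violet | 40.0 | 9 | 54 |
| green | 2.00 | 15 | 24 |
| green | 6.00 | 16 | 41 |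
| green | 12.0 | 13 | 50 |
| green | 15.0 | 13 | 53 |
| green | 25.0 | 11 | 53 |
| green | 30.0 | 8 | 57 |
| green | 40.0 | 11 | 57 |

(each reading ± 1.5 percentage points)

- steps thought possible: isomer of the product B + catalyst <-> substrate + catalyst; target + catalyst <-> isomer of the product A + catalyst; substrate + catalyst <-> target + catalyst; isomer of the product A + catalyst <-> isomer of the product B + catalyst

* share of target in target plus isomer of the product A at 4.0 s
* share of target in target plus isomer of the product A at 1.5 min
* share of target in target plus isomer of the product A at 50 min
* which of target and isomer of the product A there is more of at 50 min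

The steps thought possible close a ring: substrate to target, target to isomer of the product A, that to isomer of the product B, and that back to substrate, each reversible. Catalyst stands on both sides of every step, so [catalyst] stays as charged and each step is pseudo-first-order, with a rate in proportion to [catalyst].

My bench rule follows: at the same [substrate], the clock runs in proportion to the loading. So I carry the clock factor 2.00, the violet minutes that pass in one minute of a flask, which is its loading divided by violet's. Green tests the rule. Its 6.00 min make 8.95 min of violet time, and it reads 41% of isomer of the product A where violet reads 42% at 8.00 min.

The flask's 1.5 min makes 3.00 min of violet time. Violet at 3.00 min and green at 2.00 min stand there, and pooled they give me a share of 41.2%. The flask's 50 min makes 100 min of violet time, past the last violet reading. Violet's last two readings of isomer of the product A are 53% and 54%, so I pool the violet and green readings at 40.0 min and take 15.3%, with isomer of the product A ahead.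

The border comes at 4.0 s. That is 0.133 min of violet time, a fraction 0.0444 of the first violet reading, so there is nothing to copy. I expect a high share and give no figure.

The forecast gives 90% (from 65% to 98%), 41%, 15%, and isomer of the product A ahead. It says: “This is an extrapolation, and a fast route through B would lower it, so the range is wide.”

The flask gives 95.7%, 43.5% and 13.3%, with isomer of the product A at 55.6% against 8.52% of target.

    isomer of the product B + catalyst ⇌ substrate + catalyst, rate k1*[catalyst]*[isomer of the product B] forward; the back reaction follows from the equilibrium constant (k = 1.50 L mol⁻¹ min⁻¹)
    target + catalyst ⇌ isomer of the product A + catalyst, rate k2*[catalyst]*[target] forward; the back reaction follows from the equilibrium constant (K = 6.60, k = 0.0770 L mol⁻¹ min⁻¹)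
    substrate + catalyst ⇌ target + catalyst, rate k3*[substrate]*[catalyst] forward; the back reaction follows from the equilibrium constant (K = 11.0, k = 15.0 L mol⁻¹ min⁻¹)
    isomer of the product A + catalyst ⇌ isomer of the product B + catalyst, rate k4*[catalyst]*[isomer of the product A] forward; the back reaction follows from the equilibrium constant (K = 0.630, k = 2.20 L mol⁻¹ min⁻¹)

The forecast parts from the flask at 4.0 s, by 5.7 percentage points. The flask holds equal target and isomer of the product A at 1.12 min, which is 2.24 min of violet time, ahead of the first violet reading. The neighbouring flask with 2.8 mol% of catalyst has a clock factor of 0.509, so its 50 min make 25.5 min of violet time. Violet at 25.0 min reads 9% of target and 53% of isomer of the product A, a read share of 14.5%. That neighbouring flask ends with 11.8% of target and 52.9% of isomer of the product A, a share of 18.3%.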